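Z, counted in percent of the D charged, is wanted after 1.0 h from birch, oak, elm, maple and cedar, flasks that differ in their charge of L, and two earlier runs show how D leaves the solid.

| flask | D | L | remark | time |
|---|---|---|---|---|
| Tuesday's | 0.69 M | 0.034 M | run made earlier |  |
| Saturday's | 0.69 M | 0.56 M | run made earlier |  |
| birch | 0.69 M | 0.0500 M |  | 1.0 h |
| oak | 0.69 M | 0.100 M |  | 1.0 h |
| elm | 0.69 M | 0.200 M |  | 1.0 h |
| maple | 0.69 M | 0.400 M |  | 1.0 h |
| cedar | 0.69 M | 0.800 M |  | 1.0 h |

- Tuesday's (time / min: Z / %, D / %): 5.00: 0.4, 76.3; 8.00: 0, 68.6; 12.0: 0.4, 60.8; 15.0: 1.2, 57.6; 25.0: 0.5, 53.2; 40.0: 1.1, 51.8; 60.0: 0.9, 50.1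
- Saturday's (time / min: Z / %, D / %): 3.00: 0.8, 83.6; 10.0: 2.3, 63.2; 15.0: 5.0, 56.3; 25.0: 9.0, 47.6; 40.0: 15.8, 38.2; 50.0: 19.6, 34.4; 60.0: 23.3, 30.2

(standard deviation of a reading: 0.5 percentage points)

- given per volume of solution although it is solid: D
- at the start none of D is in solution
- "hardly changes" means that all values lie within two and a half points (for a concentration: within two and a half percent of the largest)

- amount of Z at the end, in percent of the D charged for birch, oak, elm, maple, cedar, in this order
- how the row runs (rises all the way / hardly changes / falls all the way / rises, then falls / falls, then rises)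

At 60.0 min, the D neither left as solid nor found as Z, which we take as dissolved D, stood at 49.0% of the charge in Tuesday's run and 46.5% in Saturday's, although L was charged at 0.034 M and 0.56 M. So we treat dissolved D as a nearly constant partner and write the balance of L as a pseudo-first-order loss, in which, with that partner held fixed, equal fractions of different charges of L react in equal times. Saturday's last reading puts 28.7% of its L into Z, and this share, f, the fraction of the charged L found as Z after the hour, makes Z in percent of D equal to f times the charge of L over the charge of D. Our reckoning gives 2.08% for birch and 33.3% for cedar, and because this estimate for cedar is less than the 50.1% of D read as solid at the end of Tuesday's run, we expect solid to remain in cedar and the row to keep rising.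

The forecast gives 2.2%, 4.3%, 8.6%, 16.7% and 32%, which at cedar is less than our figure, and the shape rises all the way, on the ground that “Solid D remains even for cedar, so the row keeps rising.”

The flasks give 2.10%, 4.18%, 8.28%, 16.3% and 31.4%, and the row rises all the way.

    D ⇌ J, rate k1*(cs1 - [J]) while solid is left; crystals form when [J] > cs1 (solubility = 0.330 M, k = 0.00228 s⁻¹)
    J + L ⇌ Z (K = 52.0 M⁻¹, k = 3.86 × 10⁻⁴ M⁻¹ s⁻¹)
    J + Z → X (k = 1.34 × 10⁻⁴ M⁻¹ s⁻¹)
    L → G (k = 2.39 × 10⁻⁵ s⁻¹)
    L → Q (k = 2.06 × 10⁻⁷ s⁻¹)

Z follows the charge of L nearly in step: against the 28.7% read from Saturday's run, the share of L found as Z is 29.0% in birch and 27.1% in cedar, while J, the dissolved D, stands at 47.5% in birch and 43.4% in cedar at 1.00 h. Carried to Tuesday's run, f gives 1.41% of Z, and the reading at 60.0 min is 0.9%.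

The runs stem from a simulated flask with made-up constants; noise was put on by code.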